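If you are choosing a temperature for a coupling whose product can react on or fall apart again, ask first how long a molecule of target survives in the flask.

    starting material + target → side product (k1 = 0.033 /M/s, Ea1 = 44.0 kJ/mol)
    2 coupling partner → self-condensation product (k2 = 0.0077 /M/s, Ea2 = 63.0 kJ/mol)
    starting material + coupling partner ⇌ target (K3 = 3.1 /M, k3 = 0.059 /M/s, Ea3 = 52.0 kJ/mol, ΔH3 = −52.0 kJ/mol)
    starting material + coupling partner ⇌ isomer of the product (K4 = 13 /M, k4 = 0.027 /M/s, Ea4 = 59.0 kJ/mol, ΔH4 = −6.00 kJ/mol)
    (constants at 40 °C)

| setting | alder | cedar |
|---|---|---|
| starting material | 0.30 M | 0.30 M |
| coupling partner | 0.600 equiv | 0.600 equiv |
| temperature | 40 °C | 10 °C |
| time | 4.0 min | 4.0 min |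

- in percentages every species weighs as the starting material in it: one side product counts as two
- a step written with two of one species runs at k times the square of its concentration and takes two of it each time
- constants are those at 40 °C; use the activation energies and enthalpies for any other temperature

- the best flask by amount of target, in percent of the starting material charged; "all alike" if 1.5 percentage points covers them all (alder / cedar / all alike)
- amount of target at the end, in percent of the starting material charged, alder
- amount of target at the end, in percent of the starting material charged, cedar

Go through the constants in turn and ask what an error in each would cost. An error in the self-condensation constant costs little at first: at the start of alder it takes coupling partner at 0.166 /min, slower than the 1.55 /min of the two couplings together.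

The isomer's constants count as a share. In cedar at the start, the forward step to target uses starting material 2.9 times as fast as the forward step to isomer, so an error there shifts how the coupling partner, charged at 0.600 equiv, divides.

What must be known well is what removes target once it exists, namely its reaction with starting material and its back step. Add these two exits at the charged c(starting material):

lifetime = 1 / (side-step constant × c(starting material) + forward constant / equilibrium constant)

alder: 1 / (0.594 /min + 1.14 /min) = 0.576 min

cedar: 1 / (0.0991 /min + 0.0166 /min) = 8.64 min

Carry this target lifetime, the relaxation time of the target. The number to get right differs by flask. In alder, at the charged c(starting material), the back step is the faster exit, so you need its two constants; in cedar the side step is faster, so you need the side-step constant.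

Against the 4.0 min allowed, alder's lifetime is short and cedar's long. The time allowed holds alder's lifetime 6.94 times and cedar's 0.463 times, so I expect target in alder to be lost as it forms and target in cedar to collect. I commit to cedar ahead, but my reckoning stops there and gives no percentages.

The forecast names cedar, with 6.5% in alder and 15.3% in cedar, holding that in the cold “the target is effectively kinetically trapped”.

The simulation gives 5.72% in alder and 15.6% in cedar, so cedar is the best flask. At the end of cedar, target is still made 2.50 times as fast as it is used, each step taken net. With 71.7% of the starting material left there, cedar's lifetime has grown from 8.64 min to 11.4 min, beyond the time allowed. The neighbour of cedar charged with 2.40 equiv of coupling partner starts from that same 8.64 min, and it ends with 27.3% of starting material, a lifetime of 22.9 min and 44.4% of target.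

All constants are those of an exercise; no experiment stands behind them.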